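The α‑acetoxy ketone of the ten‑membered carbocycle (ring carbons C1–C10), with the C3 carbonyl beside the fully substituted C4 carbinol, is read as the retron of a carbonyl–carbonyl reductive coupling, so the ring is cut at C3–C4. A low‑valent titanium pinacol macrocyclisation of an open‑chain keto aldehyde closes the ring, forms the hindered C3–C4 bond, installs both oxygens and creates the C4 stereocentre in one operation. The precursor is a trans‑β,γ‑disubstituted γ‑lactone carrying a C3 aldehyde arm and a C4 methyl ketone arm, its α‑methylene unit masked as the dimethylamine adduct. It is assembled by crotylboration, an auxiliary‑controlled aldol–lactonisation and a methallylboration.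

Key step: step 14

Remarks and assumptions
- Atom labels (germacrane‑type): ring C1 (CHOH), C2 (CH2), C3 (C=O), C4 (C(CH3)OAc), C5 (CH2), C6 (CH–O‑angeloyl), C7 and C8 (lactone fusion, C8 bears the ring oxygen), C9 (CH2), C10 (CHCH3); lactone C11 (α‑carbon), C12 (C=O), C13 (exocyclic CH2). Target configuration: 1S,4R,6S,7S,8R,10R; lactone trans‑fused.
- Compounds 1, 7 and 8 are taken as commercially available.
- C11 in 16–22 is drawn as the expected isomer (aminomethyl trans to the C7 substituent); this centre is removed in step 17.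
- Diol 19 is expected as a mixture of C3 epimers, so C3 is left undefined in its SMILES; both epimers converge in step 15.

Step 1
Reactants: 1 3-[(4-methoxybenzyl)oxy]propanal
Product: 2 (3S,4R)-1-[(4-methoxybenzyl)oxy]-4-methylhex-5-en-3-ol
Conditions: trans-2-butene, KOt-Bu, n-BuLi, THF, −78 → −45 °C; (+)-Ipc2BOMe, −78 °C; BF3·OEt2; then 1, −78 °C; NaOH, H2O2, 23 °C
Reagents that add atoms: trans-2-butene, C/C=C/C
Why: Diisopinocampheylborane crotylboration: the (E)-crotylborane reacts through a closed chair transition state (anti product) and the isopinocampheyl groups from (+)-Ipc2BOMe direct attack to the Re face of the aldehyde, which sets C1 (S) and C10 (R).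

Step 2
Reactants: 2 (3S,4R)-1-[(4-methoxybenzyl)oxy]-4-methylhex-5-en-3-ol
Product: 3 (3S,4R)-3-(tert-butyldimethylsilyloxy)-1-[(4-methoxybenzyl)oxy]-4-methylhex-5-ene
Conditions: TBSOTf, 2,6-lutidine, CH2Cl2, −78 → 0 °C
Reagents that add atoms: tert-butyldimethylsilyl triflate, CC(C)(C)[Si](C)(C)OS(=O)(=O)C(F)(F)F
Why: Silyl ether formation with a silyl triflate and a hindered pyridine base protects the C1 hydroxyl until the last step.

Step 3
Reactants: 3 (3S,4R)-3-(tert-butyldimethylsilyloxy)-1-[(4-methoxybenzyl)oxy]-4-methylhex-5-ene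
Product: 5 (3R,4S)-4-(tert-butyldimethylsilyloxy)-6-[(4-methoxybenzyl)oxy]-3-methylhexan-1-ol, via B-alkyl-9-BBN adduct 4 (not isolated)
Conditions: 9-BBN, THF, 0 → 23 °C; then NaOH, H2O2, 0 °C
Reagents that add atoms: hydrogen peroxide, OO
Why: Anti-Markovnikov hydroboration–oxidation places boron, then hydroxyl, on the terminal carbon (future C8) of the only alkene and does not touch the stereocentres.

Step 4
Reactants: 5 (3R,4S)-4-(tert-butyldimethylsilyloxy)-6-[(4-methoxybenzyl)oxy]-3-methylhexan-1-ol
Product: 6 (3R,4S)-4-(tert-butyldimethylsilyloxy)-6-[(4-methoxybenzyl)oxy]-3-methylhexanal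
Conditions: (COCl)2, DMSO, CH2Cl2, −78 °C; Et3N, −78 → 0 °C
Reagents that add atoms: none
Why: Swern oxidation gives the C8 aldehyde, which has no epimerisable α-stereocentre (C9 is CH2), and leaves both ethers intact.

Step 5
Reactants: 7 3-(methoxycarbonyl)but-3-enoic acid; 8 (S)-4-benzyl-1,3-thiazolidine-2-thione
Product: 9 methyl 4-[(S)-4-benzyl-2-thioxo-1,3-thiazolidin-3-yl]-2-methylidene-4-oxobutanoate
Conditions: EDC·HCl, DMAP (cat.), CH2Cl2, 0 → 23 °C
Reagents that add atoms: none
Why: Carbodiimide-mediated N-acylation attaches the chiral auxiliary to the saturated carboxyl group of the itaconate half-ester, which supplies C6, C7, C11, C12 and C13 in one piece.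

Step 6
Reactants: 6 (3R,4S)-4-(tert-butyldimethylsilyloxy)-6-[(4-methoxybenzyl)oxy]-3-methylhexanal; 9 methyl 4-[(S)-4-benzyl-2-thioxo-1,3-thiazolidin-3-yl]-2-methylidene-4-oxobutanoate
Product: 11 trans-lactone thioimide (α-methylene-γ-butyrolactone with the N-acyl thiazolidinethione carbonyl on C7), via open-chain syn-aldol adduct 10 (not isolated)
Conditions: 9, TiCl4 (1.05 equiv), i-Pr2NEt (1.1 equiv), N-methyl-2-pyrrolidone (1.0 equiv), CH2Cl2, −78 → 0 °C; then 6, −78 °C; aqueous NH4Cl; then camphorsulfonic acid (cat.), CH2Cl2, 23 °C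
Reagents that add atoms: none
Why: Titanium enolate aldol addition of an N-acyl thiazolidinethione: the chlorotitanium (Z)-enolate adds through its α-carbon (C7) in a non-chelated Zimmerman–Traxler chair on the face opposite the benzyl group, giving the auxiliary-controlled syn adduct (7S,8R), and acid then closes the γ-lactone from the C8 hydroxyl onto the acrylate ester so that C6 and C9 are trans.

Step 7
Reactants: 11 trans-lactone thioimide
Product: 12 lactone aldehyde (C6 formyl group on C7 of the α-methylene lactone)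
Conditions: i-Bu2AlH (1.2 equiv), CH2Cl2, −78 °C; aqueous Rochelle salt; crude aldehyde used at once
Reagents that add atoms: none
Why: Hydride reduction of the activated N-acyl thiazolidinethione stops at the aldehyde through a stable chelated aluminium hemithioaminal at −78 °C, a temperature at which the conjugated lactone is not reduced.

Step 8
Reactants: 12 lactone aldehyde
Product: 13 (6S)-homoallylic alcohol (C6 carbinol carrying the 2-methylallyl group C5–C4(CH3)=CH2)
Conditions: 2-methylallylmagnesium chloride, (−)-Ipc2BOMe, Et2O, 0 → 23 °C; then 12, Et2O, −78 °C; pH 7 buffer, MeOH, H2O2, 0 °C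
Reagents that add atoms: 2-methylallylmagnesium chloride, CC(=C)C[Mg]Cl
Why: Diisopinocampheylborane methallylboration: the reagent from (−)-Ipc2BOMe delivers the methallyl group to the Si face of the aldehyde through a chair transition state, a sense matched with Felkin–Anh addition anti to C8, and sets C6 (S).

Step 9
Reactants: 13 (6S)-homoallylic alcohol
Product: 14 C6 angelate (PMB ether)
Conditions: angelic acid, 2,4,6-trichlorobenzoyl chloride, Et3N, toluene, 23 °C; then 13, toluene, 75 °C
Reagents that add atoms: angelic acid, C/C=C(/C)C(=O)O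
Why: Yamaguchi-type esterification through the mixed 2,4,6-trichlorobenzoic anhydride acylates the hindered secondary alcohol without a nucleophilic catalyst, which avoids addition–elimination isomerisation of the (Z)-2-methylbut-2-enoyl group.

Step 10
Reactants: 14 C6 angelate (PMB ether)
Product: 15 C3 primary alcohol
Conditions: DDQ, CH2Cl2/pH 7 buffer, 0 °C
Reagents that add atoms: none
Why: Oxidative cleavage of the electron-rich p-methoxybenzyl ether by DDQ frees the C3 hydroxyl and leaves the silyl ether, both esters and both alkenes untouched.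

Step 11
Reactants: 15 C3 primary alcohol
Product: 16 dimethylamine adduct (C13 dimethylaminomethyl lactone)
Conditions: Me2NH (2 M in THF), THF, 0 → 23 °C
Reagents that add atoms: dimethylamine, CNC
Why: Aza-Michael addition of dimethylamine to the unhindered α-methylene lactone (the trisubstituted angelate does not react) masks the acrylate before the reductive ring closure, protonation placing the aminomethyl group trans to the C7 substituent.

Step 12
Reactants: 16 dimethylamine adduct
Product: 17 C4 methyl ketone
Conditions: OsO4 (cat.), NaIO4, 2,6-lutidine, dioxane/H2O, 23 °C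
Reagents that add atoms: OsO4, O=[Os](=O)(=O)=O, reoxidised by NaIO4, [Na+].[O-]I(=O)(=O)=O (source of the ketone oxygen)
Why: Lemieux–Johnson oxidation: OsO4 dihydroxylates the electron-rich 1,1-disubstituted alkene much faster than the electron-poor angelate and NaIO4 cleaves the diol to the methyl ketone.

Step 13
Reactants: 17 C4 methyl ketone
Product: 18 keto aldehyde (C3 aldehyde, C4 methyl ketone)
Conditions: (COCl)2, DMSO, CH2Cl2, −78 °C; Et3N, −78 → −20 °C
Reagents that add atoms: none
Why: Swern oxidation converts the primary alcohol to the C3 aldehyde under conditions that tolerate the tertiary amine and do not eliminate the β-silyloxy or β-acyloxy groups.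

Step 14
Reactants: 18 keto aldehyde
Product: 19 ten-membered 3,4-diol (4R; mixture of C3 epimers)
Conditions: TiCl3(DME)1.5, Zn–Cu couple, DME, reflux (slurry of low-valent titanium); cool to 25 °C; 18 added by syringe pump over 30 h (high dilution); aqueous K2CO3
Reagents that add atoms: none
Why: Low-valent titanium reduces the C3 aldehyde and the C4 methyl ketone to titanium-bound ketyls held on the same metal surface, and their carbon–carbon coupling (a McMurry-type pinacol macrocyclisation of a keto aldehyde, the closest precedent being titanium-mediated pinacol closures of eight- to fourteen-membered carbocycles) forms C3–C4 irreversibly at 25 °C, below the temperature at which the diolate is deoxygenated. The ten-membered ring is closed in a 10-exo-trig sense with respect to the attacked ketone C=O, the template effect of titanium offsetting the entropic cost. C4 is set by the face of the ketone that C3 attacks: the 4R centre requires the Si face (O > C5 > CH3), proposed to be the face exposed when the C4 methyl group and the C6 angelate both point to the periphery of the forming ring while the trans-fused lactone fixes the C5–C8 segment; this facial preference is the main uncertainty of the route. C3 is set unselectively and is erased in step 15. The step needs selectivity for the two ketyl-forming carbonyls over four ester-type carbonyls, secured by the mild temperature and by the masking of the α-methylene lactone (a ketyl acceptor) in step 11, and it needs cyclisation to beat dimerisation, secured by slow addition at high dilution.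

Step 15
Reactants: 19 ten-membered 3,4-diol
Product: 20 α-hydroxy ketone (C3 ketone, C4 tertiary alcohol)
Conditions: (COCl)2, DMSO, CH2Cl2, −78 °C; Et3N, −78 → −30 °C
Reagents that add atoms: none
Why: Swern oxidation oxidises only the secondary C3 carbinol of the vicinal diol, the tertiary C4 hydroxyl being inert, so both C3 epimers converge on one ketol without C–C cleavage.

Step 16
Reactants: 20 α-hydroxy ketone
Product: 21 C4 acetate
Conditions: Ac2O, DMAP, Et3N, CH2Cl2, 23 → 40 °C
Reagents that add atoms: acetic anhydride, CC(=O)OC(C)=O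
Why: DMAP-catalysed acylation esterifies the tertiary α-ketol hydroxyl, activated by the neighbouring carbonyl, with retention at C4.

Step 17
Reactants: 21 C4 acetate
Product: 23 O-silyl target (α-methylene lactone restored), via trimethylammonium iodide 22 (not isolated)
Conditions: MeI, THF, 23 °C; then aqueous NaHCO3/CH2Cl2, 23 °C
Reagents that add atoms: none
Why: N-methylation followed by E1cB (Hofmann-type) elimination of trimethylamine from the β-ammonio lactone under mild base regenerates the α-methylene lactone without touching the β-silyloxy ketone.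

Step 18
Reactants: 23 O-silyl target
Product: 24 target CNP0141210.6
Conditions: HF·pyridine, pyridine, THF, 0 → 23 °C
Reagents that add atoms: none
Why: Fluoride-mediated desilylation under buffered acidic conditions frees the C1 hydroxyl and avoids the retro-aldol and elimination pathways that a basic fluoride source would open for the β-hydroxy ketone.

Compound list
1 | 3-[(4-methoxybenzyl)oxy]propanal | O=CCCOCc1ccc(OC)cc1 | starting material
2 | (3S,4R)-1-[(4-methoxybenzyl)oxy]-4-methylhex-5-en-3-ol | C=C[C@@H](C)[C@@H](O)CCOCc1ccc(OC)cc1 | intermediate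
3 | (3S,4R)-3-(tert-butyldimethylsilyloxy)-1-[(4-methoxybenzyl)oxy]-4-methylhex-5-ene | C=C[C@@H](C)[C@@H](O[Si](C)(C)C(C)(C)C)CCOCc1ccc(OC)cc1 | intermediate
4 | B-alkyl-9-BBN adduct of 3 (boron on the terminal carbon) | C1CC2CCCC(C1)B2CC[C@@H](C)[C@@H](O[Si](C)(C)C(C)(C)C)CCOCc1ccc(OC)cc1 | intermediate
5 | (3R,4S)-4-(tert-butyldimethylsilyloxy)-6-[(4-methoxybenzyl)oxy]-3-methylhexan-1-ol | OCC[C@@H](C)[C@@H](O[Si](C)(C)C(C)(C)C)CCOCc1ccc(OC)cc1 | intermediate
6 | (3R,4S)-4-(tert-butyldimethylsilyloxy)-6-[(4-methoxybenzyl)oxy]-3-methylhexanal | O=CC[C@@H](C)[C@@H](O[Si](C)(C)C(C)(C)C)CCOCc1ccc(OC)cc1 | intermediate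
7 | 3-(methoxycarbonyl)but-3-enoic acid (itaconic acid 1-methyl ester) | C=C(CC(=O)O)C(=O)OC | starting material
8 | (S)-4-benzyl-1,3-thiazolidine-2-thione | S=C1N[C@@H](Cc2ccccc2)CS1 | starting material
9 | methyl 4-[(S)-4-benzyl-2-thioxo-1,3-thiazolidin-3-yl]-2-methylidene-4-oxobutanoate | C=C(CC(=O)N1[C@@H](Cc2ccccc2)CSC1=S)C(=O)OC | intermediate
10 | open-chain syn-aldol adduct: methyl ester with C7 (S) carrying the thioimide carbonyl and the 2-propenoate unit, C8 (R) carbinol | COC(=O)C(=C)[C@H](C(=O)N1[C@@H](Cc2ccccc2)CSC1=S)[C@H](O)C[C@@H](C)[C@@H](O[Si](C)(C)C(C)(C)C)CCOCc1ccc(OC)cc1 | intermediate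
11 | trans-lactone thioimide: (4S,5R)-3-methylidene-γ-butyrolactone, C4 (= C7) bearing the N-acyl thiazolidinethione carbonyl, C5 (= C8) bearing the C9–C3 chain | C=C1C(=O)O[C@H](C[C@@H](C)[C@@H](O[Si](C)(C)C(C)(C)C)CCOCc2ccc(OC)cc2)[C@H]1C(=O)N1[C@@H](Cc2ccccc2)CSC1=S | intermediate
12 | lactone aldehyde: as 11 with a formyl group (C6) on C7 | C=C1C(=O)O[C@H](C[C@@H](C)[C@@H](O[Si](C)(C)C(C)(C)C)CCOCc2ccc(OC)cc2)[C@H]1C=O | intermediate
13 | (6S)-homoallylic alcohol: C7 bears CH(OH)CH2C(CH3)=CH2; other centres as in 12 | C=C1C(=O)O[C@H](C[C@@H](C)[C@@H](O[Si](C)(C)C(C)(C)C)CCOCc2ccc(OC)cc2)[C@H]1[C@@H](O)CC(C)=C | intermediate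
14 | C6 angelate [(Z)-2-methylbut-2-enoate] of 13 | C=C1C(=O)O[C@H](C[C@@H](C)[C@@H](O[Si](C)(C)C(C)(C)C)CCOCc2ccc(OC)cc2)[C@H]1[C@@H](OC(=O)/C(C)=C\C)CC(C)=C | intermediate
15 | C3 primary alcohol (PMB removed) | C=C1C(=O)O[C@H](C[C@@H](C)[C@@H](O[Si](C)(C)C(C)(C)C)CCO)[C@H]1[C@@H](OC(=O)/C(C)=C\C)CC(C)=C | intermediate
16 | dimethylamine adduct: (11R)-13-(dimethylamino)-11,13-dihydro lactone | CN(C)C[C@@H]1C(=O)O[C@H](C[C@@H](C)[C@@H](O[Si](C)(C)C(C)(C)C)CCO)[C@H]1[C@@H](OC(=O)/C(C)=C\C)CC(C)=C | intermediate
17 | C4 methyl ketone (C3 still a primary alcohol) | CN(C)C[C@@H]1C(=O)O[C@H](C[C@@H](C)[C@@H](O[Si](C)(C)C(C)(C)C)CCO)[C@H]1[C@@H](OC(=O)/C(C)=C\C)CC(C)=O | intermediate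
18 | keto aldehyde: C3 aldehyde and C4 methyl ketone on the masked lactone | CN(C)C[C@@H]1C(=O)O[C@H](C[C@@H](C)[C@@H](O[Si](C)(C)C(C)(C)C)CC=O)[C@H]1[C@@H](OC(=O)/C(C)=C\C)CC(C)=O | intermediate
19 | ten-membered 3,4-diol: 4R tertiary carbinol, C3 epimer mixture, 1-O-silyl, 6-O-angeloyl, masked lactone | CN(C)C[C@@H]1C(=O)O[C@@H]2C[C@@H](C)[C@@H](O[Si](C)(C)C(C)(C)C)CC(O)[C@](C)(O)C[C@H](OC(=O)/C(C)=C\C)[C@@H]12 | intermediate
20 | α-hydroxy ketone: C3 ketone, (4R)-hydroxyl | CN(C)C[C@@H]1C(=O)O[C@@H]2C[C@@H](C)[C@@H](O[Si](C)(C)C(C)(C)C)CC(=O)[C@](C)(O)C[C@H](OC(=O)/C(C)=C\C)[C@@H]12 | intermediate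
21 | C4 acetate of 20 | CN(C)C[C@@H]1C(=O)O[C@@H]2C[C@@H](C)[C@@H](O[Si](C)(C)C(C)(C)C)CC(=O)[C@](C)(OC(C)=O)C[C@H](OC(=O)/C(C)=C\C)[C@@H]12 | intermediate
22 | trimethylammonium iodide of 21 | C[N+](C)(C)C[C@@H]1C(=O)O[C@@H]2C[C@@H](C)[C@@H](O[Si](C)(C)C(C)(C)C)CC(=O)[C@](C)(OC(C)=O)C[C@H](OC(=O)/C(C)=C\C)[C@@H]12.[I-] | intermediate
23 | 1-O-tert-butyldimethylsilyl ether of the target | C=C1C(=O)O[C@@H]2C[C@@H](C)[C@@H](O[Si](C)(C)C(C)(C)C)CC(=O)[C@](C)(OC(C)=O)C[C@H](OC(=O)/C(C)=C\C)[C@@H]12 | intermediate
24 | CNP0141210.6 (1S,4R,6S,7S,8R,10R) | C=C1C(=O)O[C@@H]2C[C@@H](C)[C@@H](O)CC(=O)[C@](C)(OC(C)=O)C[C@H](OC(=O)/C(C)=C\C)[C@@H]12 | target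

Total step count: 18. Longest linear sequence: 17 steps (steps 1–4 and 6–18; step 5 is a one-step side branch).

Steps most likely to fail

1. Step 14. Intermolecular ketyl coupling or plain reduction of the aldehyde may outrun closure of the ten-membered ring, and C3 may add to the Re face of the C4 ketone and give the C4 epimer.

2. Step 6. The titanium dienolate of 9 may add in Michael fashion to the acrylate unit of a second molecule or react through its γ-carbon (C13), and the exocyclic double bond may move into conjugation once C7 carries an acidic hydrogen. The fallback sets out from 6.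
- Zinc-alkynylide addition of methyl propiolate (Me2Zn, the ProPhenol enantiomer that gives the 8R carbinol, toluene) gives the hydroxy ynoate F1.
- Semi-hydrogenation (H2, Pd/CaCO3 poisoned with Pb(OAc)2, quinoline) with lactonisation on work-up gives the butenolide F2.
- A vinyl cuprate (CH2=CHMgBr, CuBr·SMe2, Me3SiCl, THF, −78 °C) adds trans to the C8 side chain; the enolate, regenerated with MeLi, is trapped with CH2=NMe2+ I− to give the already masked dimethylaminomethyl vinyl lactone F3.
- Ozonolysis of the vinyl group on the trifluoroacetate salt (O3, CH2Cl2/MeOH, −78 °C; Me2S) gives the masked lactone aldehyde F4, which has no β,γ-unsaturation.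
- Methallylboration as in step 8 gives the masked homoallylic alcohol F5, and angeloylation as in step 9 gives the masked angelate F6.
- Cleavage of the PMB ether (MgBr2·OEt2, Me2S, CH2Cl2) comes back to the route at 16.

3. Step 9. The (Z)-2-methylbut-2-enoyl group may isomerise to the (E)-tigloyl group during acyl transfer, and under the warm basic conditions the free C6 hydroxyl may attack the lactone carbonyl (translactonisation to the C6–O lactone). The fallback sets out from 13. Esterification with 2-[bis(2,2,2-trifluoroethoxy)phosphoryl]propanoic acid (N,N'-dicyclohexylcarbodiimide, DMAP cat., CH2Cl2, 0 °C) gives the phosphonate ester F7. A Still–Gennari olefination with acetaldehyde (KN(SiMe3)2, 18-crown-6, THF, −78 °C) then builds the Z-configured ester on the molecule and comes back to the route at 14.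

Further compounds
F1 | step 6 | methyl (4R)-4-hydroxyalk-2-ynoate from 6 and methyl propiolate | COC(=O)C#C[C@H](O)C[C@@H](C)[C@@H](O[Si](C)(C)C(C)(C)C)CCOCc1ccc(OC)cc1
F2 | step 6 | (5R)-5-substituted furan-2(5H)-one (butenolide) | O=C1C=C[C@@H](C[C@@H](C)[C@@H](O[Si](C)(C)C(C)(C)C)CCOCc2ccc(OC)cc2)O1
F3 | step 6 | trans,trans 3-(dimethylaminomethyl)-4-vinyl-γ-butyrolactone | CN(C)C[C@@H]1C(=O)O[C@H](C[C@@H](C)[C@@H](O[Si](C)(C)C(C)(C)C)CCOCc2ccc(OC)cc2)[C@H]1C=C
F4 | step 6 | masked lactone aldehyde (C6 formyl on C7) | CN(C)C[C@@H]1C(=O)O[C@H](C[C@@H](C)[C@@H](O[Si](C)(C)C(C)(C)C)CCOCc2ccc(OC)cc2)[C@H]1C=O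
F5 | step 6 | masked (6S)-homoallylic alcohol | CN(C)C[C@@H]1C(=O)O[C@H](C[C@@H](C)[C@@H](O[Si](C)(C)C(C)(C)C)CCOCc2ccc(OC)cc2)[C@H]1[C@@H](O)CC(C)=C
F6 | step 6 | masked C6 angelate, PMB ether | CN(C)C[C@@H]1C(=O)O[C@H](C[C@@H](C)[C@@H](O[Si](C)(C)C(C)(C)C)CCOCc2ccc(OC)cc2)[C@H]1[C@@H](OC(=O)/C(C)=C\C)CC(C)=C
F7 | step 9 | C6 2-[bis(2,2,2-trifluoroethoxy)phosphoryl]propanoate of 13 (epimers at the phosphonate carbon) | C=C1C(=O)O[C@H](C[C@@H](C)[C@@H](O[Si](C)(C)C(C)(C)C)CCOCc2ccc(OC)cc2)[C@H]1[C@@H](OC(=O)C(C)P(=O)(OCC(F)(F)F)OCC(F)(F)F)CC(C)=C
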